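**Retrosynthetic overview**

1. Target 11 comes from isopropyl ether 10 by BCl3 dealkylation, and 10 from phenol 9 by O-methylation; only oxygen substituents change after the key step.
2. The strategy rests on ring A of 9: C1 (OH, later OMe) lies between C2 (aryloxy) and C6–H, with Br on C4 para to C1. Cutting C2–C3 and C5–C6 gives the ketone unit C6–C1–C2 of aryloxyacetone 5 and the unit C3–C4(Br)–C5 of 2-bromomalonaldehyde 6.
3. In base the dialdehyde is a poorly electrophilic enolate, and as the free acid it can hand bromine to an enolate. It is therefore used as its bis(dimethyliminium) form, vinamidinium salt 7.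
4. Ketone 5 comes from 2-isopropoxyphenol 1 by bromination para and then ortho to the hydroxyl, followed by O-alkylation with chloroacetone 4.
5. Ring order: ring B is bought as an arene; ring A is the only ring built, in step 5.

Key step: step 5

Assumption: cation 7 and aminodienone 8 are push–pull polyenes whose double-bond geometry equilibrates under the conditions, so their SMILES carry no E/Z descriptors; the target has no stereocentre.

**Route**

Step 1
Reactants: 1 2-isopropoxyphenol
Product: 2 4-bromo-2-isopropoxyphenol
Conditions: NBS (1.0 equiv), MeCN, 0 °C
Reagents that add atoms: N-bromosuccinimide, O=C1CCC(=O)N1Br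
Why: Electrophilic aromatic bromination; the free hydroxyl, made the stronger donor by its hydrogen bond to the neighbouring isopropoxy oxygen, should direct the first bromine para to itself, as in the monobromination of guaiacol.

Step 2
Reactants: 2 4-bromo-2-isopropoxyphenol
Product: 3 2,4-dibromo-6-isopropoxyphenol
Conditions: NBS (1.05 equiv), iPr2NH (0.1 equiv), CH2Cl2, 0 °C to rt
Reagents that add atoms: N-bromosuccinimide, O=C1CCC(=O)N1Br
Why: Amine-mediated ortho-bromination of a phenol; the N-bromoamine formed in the flask is delivered through a hydrogen bond to the hydroxyl, so the one free ortho position should be brominated in preference to the carbon para to the isopropoxy group.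

Step 3
Reactants: 3 2,4-dibromo-6-isopropoxyphenol; 4 chloroacetone
Product: 5 1-(2,4-dibromo-6-isopropoxyphenoxy)propan-2-one
Conditions: K2CO3, KI (cat.), acetone, reflux
Reagents that add atoms: none
Why: Williamson ether synthesis; the acidic dibromophenol is deprotonated by K2CO3 and the phenoxide displaces halide from the unhindered, highly reactive alpha-halo ketone, so the two ortho substituents should not block the SN2 step.

Step 4
Reactants: 6 2-bromomalonaldehyde
Product: 7 2-bromo-1,3-bis(dimethylamino)trimethinium tetrafluoroborate
Conditions: Me2NH (2.05 equiv), HBF4 (48% aq., 1.0 equiv), EtOH, 0 °C to reflux, water removed as toluene azeotrope; crystallise from EtOH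
Reagents that add atoms: dimethylamine, CNC; tetrafluoroboric acid, [H+].F[B-](F)(F)F
Why: Condensation of a 1,3-dialdehyde with a secondary amine and its ammonium salt (enaminal formation, then iminium formation) gives the vinamidinium salt, the same reaction type that gives malonaldehyde dianil salts, and the bromine stays on an sp2 carbon throughout so it should not be displaced.

Step 5
Reactants: 5 1-(2,4-dibromo-6-isopropoxyphenoxy)propan-2-one; 7 2-bromo-1,3-bis(dimethylamino)trimethinium tetrafluoroborate
Product: 9 4-bromo-2-(2,4-dibromo-6-isopropoxyphenoxy)phenol, via aminodienone 8 (not isolated)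
Conditions: 5 and 7 (1:1), KOtBu (1.1 equiv), THF, 0 °C to rt; then KOtBu (1.3 equiv), 60 °C; aq. HCl work-up
Reagents that add atoms: none
Why: KOtBu converts 5 into its enolate, which adds through the more acidic aryloxymethylene carbon to a terminal carbon of cation 7 and loses Me2NH to give aminodienone 8 (vinylogous addition–elimination). A second equivalent of base enolises the methyl group, and the resulting 1-oxidohexatriene closes ring A by joining the methyl carbon to the aminomethine carbon, a 6π electrocyclisation equivalent to a favoured 6-(enolendo)-exo-trig attack of the enolate on the terminal C–N carbon; loss of the second Me2NH then aromatises the ring to the phenoxide. The closest known reaction type is the [3+3] benzannulation of ketones bearing two enolisable alpha carbons with vinamidinium salts, the activated counterpart of the nitromalonaldehyde–ketone phenol synthesis. No stereocentre is formed, and the push–pull diene of 8 isomerises freely, so the cis arrangement needed for closure is accessible. The step needs a single substitution pattern and 1:1 coupling: the pattern is fixed by construction, because the carbonyl carbon becomes C–OH, the CBr carbon lands para to it and the aryloxy carbon ortho whichever alpha carbon attacks first, and adding base to an equimolar mixture of 5 and 7 traps the enolate as it forms and limits self-aldol and double condensation. Ring B carries only aryl bromides and an isopropyl ether, which should be inert to KOtBu in THF at 60 °C.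

Step 6
Reactants: 9 4-bromo-2-(2,4-dibromo-6-isopropoxyphenoxy)phenol
Product: 10 1,5-dibromo-2-(5-bromo-2-methoxyphenoxy)-3-isopropoxybenzene
Conditions: MeI, K2CO3, DMF, rt
Reagents that add atoms: iodomethane, CI
Why: Williamson O-methylation of the only free hydroxyl in the molecule, so no selectivity question arises and the other ether and bromide groups are untouched.

Step 7
Reactants: 10 1,5-dibromo-2-(5-bromo-2-methoxyphenoxy)-3-isopropoxybenzene
Product: 11 3,5-dibromo-2-(5-bromo-2-methoxyphenoxy)phenol
Conditions: BCl3 (1 M in CH2Cl2, 2.5 equiv), CH2Cl2, −78 °C to 0 °C; then H2O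
Reagents that add atoms: none
Why: Lewis-acid ether cleavage; the boron-complexed isopropyl ether ionises through a secondary cation far more readily than a methyl aryl ether or the diaryl ether can be cleaved, so BCl3 at low temperature should remove the isopropyl group alone.

**Compound list**

1 | 2-isopropoxyphenol | CC(C)Oc1ccccc1O | starting material
2 | 4-bromo-2-isopropoxyphenol | CC(C)Oc1cc(Br)ccc1O | intermediate
3 | 2,4-dibromo-6-isopropoxyphenol | CC(C)Oc1cc(Br)cc(Br)c1O | intermediate
4 | chloroacetone (1-chloropropan-2-one) | CC(=O)CCl | starting material
5 | 1-(2,4-dibromo-6-isopropoxyphenoxy)propan-2-one | CC(=O)COc1c(OC(C)C)cc(Br)cc1Br | intermediate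
6 | 2-bromomalonaldehyde | O=CC(Br)C=O | starting material
7 | 2-bromo-1,3-bis(dimethylamino)trimethinium tetrafluoroborate | CN(C)C=C(Br)C=[N+](C)C.F[B-](F)(F)F | intermediate
8 | 5-bromo-3-(2,4-dibromo-6-isopropoxyphenoxy)-6-(dimethylamino)hexa-3,5-dien-2-one | CC(=O)C(Oc1c(OC(C)C)cc(Br)cc1Br)=CC(Br)=CN(C)C | intermediate (not isolated)
9 | 4-bromo-2-(2,4-dibromo-6-isopropoxyphenoxy)phenol | Oc1ccc(Br)cc1Oc1c(OC(C)C)cc(Br)cc1Br | intermediate
10 | 1,5-dibromo-2-(5-bromo-2-methoxyphenoxy)-3-isopropoxybenzene | COc1ccc(Br)cc1Oc1c(OC(C)C)cc(Br)cc1Br | intermediate
11 | 3,5-dibromo-2-(5-bromo-2-methoxyphenoxy)phenol | COc1ccc(Br)cc1Oc1c(O)cc(Br)cc1Br | target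

**Step count**

Total steps: 7. Longest linear sequence: 6 (steps 1, 2, 3, 5, 6, 7 from compound 1); step 4 is a one-step side branch that joins at step 5.

**Steps most likely to fail**

Step 5. The sequence may stall after the first C–C bond without ring closure, the enolate may self-condense, or the vinamidinium cation may be hydrolysed by adventitious water before it is attacked. The fallback sets out from compound 3 and comes back at compound 10. Chan–Lam O-arylation of 3 with purchased (5-bromo-2-methoxyphenyl)boronic acid F1 (Cu(OAc)2, pyridine, 4 Å molecular sieves, CH2Cl2, air, rt) forms the diaryl ether bond directly and should give 10. Ring A then arrives preformed and steps 3 to 6 are bypassed. Divalent copper at room temperature should leave the aryl bromides untouched.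

Step 2. Bromination may leak to the carbon para to the isopropoxy group, or a third bromine may be introduced. The fallback sets out from compound 1 and comes back at compound 3, replacing steps 1 and 2; the ortho bromine is placed by metalation instead of electrophilic substitution. Compound 1 is converted into its methoxymethyl ether 1-isopropoxy-2-(methoxymethoxy)benzene F2 (MOMCl, iPr2NEt, CH2Cl2). Directed ortho-lithiation next to the chelating acetal oxygen (n-BuLi, TMEDA, THF, 0 °C) gives [3-isopropoxy-2-(methoxymethoxy)phenyl]lithium F3. Quenching with 1,2-dibromotetrachloroethane gives 1-bromo-3-isopropoxy-2-(methoxymethoxy)benzene F4. HCl in MeOH removes the acetal to give 2-bromo-6-isopropoxyphenol F5, and NBS in MeCN then brominates para to the hydroxyl to give 3.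

Step 4. The double condensation may stop at the mono-enaminal, or the salt may hydrolyse back during isolation. The fallback sets out from compound 6 and comes back at compound 7; the second C–N bond is made by electrophilic activation instead of acid-mediated condensation. Compound 6 is condensed with one equivalent of Me2NH (EtOH, reflux) to give the isolable enaminal 2-bromo-3-(dimethylamino)acrylaldehyde F6. Oxalyl chloride (CH2Cl2, 0 °C) converts this vinylogous amide into the chloro-iminium salt N-(2-bromo-3-chloroprop-2-en-1-ylidene)-N-methylmethanaminium chloride F7, a vinylogous Vilsmeier reagent. Addition of Me2NH and then NaBF4 should give 7.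

**Further compounds**

F1 | step 5 | (5-bromo-2-methoxyphenyl)boronic acid | COc1ccc(Br)cc1B(O)O
F2 | step 2 | 1-isopropoxy-2-(methoxymethoxy)benzene | COCOc1ccccc1OC(C)C
F3 | step 2 | [3-isopropoxy-2-(methoxymethoxy)phenyl]lithium | [Li]c1cccc(OC(C)C)c1OCOC
F4 | step 2 | 1-bromo-3-isopropoxy-2-(methoxymethoxy)benzene | COCOc1c(Br)cccc1OC(C)C
F5 | step 2 | 2-bromo-6-isopropoxyphenol | CC(C)Oc1cccc(Br)c1O
F6 | step 4 | 2-bromo-3-(dimethylamino)acrylaldehyde | CN(C)C=C(Br)C=O
F7 | step 4 | N-(2-bromo-3-chloroprop-2-en-1-ylidene)-N-methylmethanaminium chloride | C[N+](C)=CC(Br)=CCl.[Cl-]
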